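**Retrosynthetic overview** (daucane numbering: C1 quaternary fusion carbon, C5 fusion CH, C2–C4 complete the five-membered ring, C6–C10 the seven-membered ring)
1. Target ⇒ desilylation and double tigloylation of epoxy triol 26 ⇒ singlet-oxygen ene reaction with titanium oxygen transfer (C10–O and the 8,9-oxirane from a C9=C10 alkene) and hydroxyl-directed reduction at C6 ⇒ cis-hydroazulenone 23.
2. 23 ⇒ acyclic epoxy enol silane 20 by an intramolecular (4+3) cycloaddition that forms C1–C5 and C7–C8; both carbocycles close in this one step (the five-membered ring through C1–C5 alone), the oxirane ring is made last.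
3. Enabling feature: in the seven-membered ring C6 carries oxygen between C5 and C7 (an oxyallyl unit C5–C6–C7), the other four ring atoms C1, C10, C9, C8 are a diene, and C4 next to C5 bears the tertiary hydroxyl. A C4–C5 oxirane can therefore be the leaving group at C5 and deliver the C4–OH, with C2–C3–C4 as a three-atom tether.
4. 20 ⇒ methyl ketone 18 ⇒ Sharpless epoxidation of (E)-allylic alcohol 14 (C4, C5) ⇒ syn-carbocupration of ynoate 11 (alkene geometry).
5. 11 ⇒ asymmetric propargylation of (Z)-iodoenal 4 (C2) and Suzuki coupling with (E)-propenylboronic acid ((Z,E)-diene); 4 from propargyl alcohol.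

Key step: step 14

Remark: both acyl groups in the target are (E)-2-methylbut-2-enoyl (tigloyl), so commercial tigloyl chloride is used.
Remark: for the bicyclic compounds α/β refer to the flat-drawn hydroazulene with the C15 methyl on C1 taken as β; absolute configurations are those of the SMILES strings. The route assumes that allenylboronic acid pinacol ester, (E)-prop-1-en-1-ylboronic acid, (S)-TRIP and tigloyl chloride are purchased.

**Step 1**
Reactants: 1 prop-2-yn-1-ol
Product: 3 (2Z)-3-iodo-2-methylprop-2-en-1-ol, via alkenylmagnesium alkoxide 2 (not isolated)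
Conditions: MeMgBr (2.5 equiv), CuI (10 mol%), THF/Et2O, −10 °C to rt; then I2, −10 °C
Reagents that add atoms: methylmagnesium bromide, C[Mg]Br; iodine, [I][I]
Why: Copper-catalysed anti-carbomagnesiation of the propargylic alkoxide (methyl to the internal carbon, magnesium held cis to the alkoxide in a five-membered chelate) and iodinolysis with retention should give the (Z)-iodoalkene, the future C1=C10 bond with C2 cis to iodine.

**Step 2**
Reactants: 3 (2Z)-3-iodo-2-methylprop-2-en-1-ol
Product: 4 (2Z)-3-iodo-2-methylprop-2-enal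
Conditions: MnO2 (15 equiv), CH2Cl2, rt, dark
Reagents that add atoms: none
Why: Allylic oxidation with MnO2 is neutral and mild, so the (Z)-iodoenal should form without isomerisation.

**Step 3**
Reactants: 4 (2Z)-3-iodo-2-methylprop-2-enal; 5 allenylboronic acid pinacol ester
Product: 6 (1Z,3S)-1-iodo-2-methylhex-1-en-5-yn-3-ol
Conditions: 5 (1.5 equiv), (S)-TRIP [(S)-3,3'-bis(2,4,6-triisopropylphenyl)-1,1'-binaphthyl-2,2'-diyl hydrogen phosphate] (5 mol%), 4 Å MS, toluene, 0 °C; aqueous work-up
Reagents that add atoms: none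
Why: Chiral-phosphoric-acid-catalysed propargylation of an aldehyde with an allenylboronate (six-membered SE2' transition state); the (S)-catalyst is chosen to direct addition to the Si face of the enal, which sets the (S)-carbinol (C2).

**Step 4**
Reactants: 6 (1Z,3S)-1-iodo-2-methylhex-1-en-5-yn-3-ol
Product: 7 tert-butyl{[(1Z,3S)-1-iodo-2-methylhex-1-en-5-yn-3-yl]oxy}dimethylsilane
Conditions: t-BuMe2SiCl, imidazole, DMF, rt
Reagents that add atoms: tert-butyldimethylsilyl chloride, CC(C)(C)[Si](C)(C)Cl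
Why: Standard silylation of a secondary alcohol; the silyl ether must last until step 18 and keeps the C2 oxygen apart from the two hydroxyls to be acylated.

**Step 5**
Reactants: 7 tert-butyl{[(1Z,3S)-1-iodo-2-methylhex-1-en-5-yn-3-yl]oxy}dimethylsilane; 8 (E)-prop-1-en-1-ylboronic acid
Product: 9 tert-butyldimethyl{[(4S,5Z,7E)-5-methylnona-5,7-dien-1-yn-4-yl]oxy}silane
Conditions: 8 (1.5 equiv), Pd(PPh3)4 (5 mol%), K3PO4 (3 equiv), THF/H2O, rt to 40 °C
Reagents that add atoms: none
Why: Suzuki–Miyaura coupling of an alkenyl iodide with an alkenylboronic acid is stereoretentive on both partners and should give the (5Z,7E)-diene (C2 on the inside of the diene, C14 methyl trans); copper-free conditions should leave the terminal alkyne untouched.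

**Step 6**
Reactants: 9 tert-butyldimethyl{[(4S,5Z,7E)-5-methylnona-5,7-dien-1-yn-4-yl]oxy}silane
Product: 11 methyl (5S,6Z,8E)-5-[(tert-butyldimethylsilyl)oxy]-6-methyldeca-6,8-dien-2-ynoate, via lithium acetylide 10 (not isolated)
Conditions: n-BuLi (1.05 equiv), THF, −78 °C; then ClCO2Me, −78 to 0 °C
Reagents that add atoms: methyl chloroformate, COC(=O)Cl
Why: Deprotonation of the terminal alkyne and C-acylation of the acetylide is a routine ynoate synthesis; no other acidic or electrophilic site is present.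

**Step 7**
Reactants: 11 methyl (5S,6Z,8E)-5-[(tert-butyldimethylsilyl)oxy]-6-methyldeca-6,8-dien-2-ynoate
Product: 13 methyl (2E,5S,6Z,8E)-5-[(tert-butyldimethylsilyl)oxy]-6-methyl-3-(propan-2-yl)deca-2,6,8-trienoate, via alkenylcopper adduct 12 (not isolated)
Conditions: i-PrMgCl (1.5 equiv), CuI (1.5 equiv), THF, −40 °C; then 11, −78 °C; MeOH, −78 °C
Reagents that add atoms: isopropylmagnesium chloride, CC(C)[Mg]Cl
Why: Syn-carbocupration of the ynoate at low temperature and stereoretentive protonation of the alkenylcopper should place isopropyl cis to H, so the C3 chain ends up cis to the ester carbon (the geometry needed for C3 cis to C6 on the oxirane).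

**Step 8**
Reactants: 13 methyl (2E,5S,6Z,8E)-5-[(tert-butyldimethylsilyl)oxy]-6-methyl-3-(propan-2-yl)deca-2,6,8-trienoate
Product: 14 (2E,5S,6Z,8E)-5-[(tert-butyldimethylsilyl)oxy]-6-methyl-3-(propan-2-yl)deca-2,6,8-trien-1-ol
Conditions: i-Bu2AlH (2.5 equiv), CH2Cl2, −78 °C; aq. potassium sodium tartrate
Reagents that add atoms: none
Why: 1,2-Reduction of an enoate to the allylic alcohol with diisobutylaluminium hydride; the alkene geometry is not touched.

**Step 9**
Reactants: 14 (2E,5S,6Z,8E)-5-[(tert-butyldimethylsilyl)oxy]-6-methyl-3-(propan-2-yl)deca-2,6,8-trien-1-ol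
Product: 15 [(2R,3R)-3-{(2S,3Z,5E)-2-[(tert-butyldimethylsilyl)oxy]-3-methylhepta-3,5-dien-1-yl}-3-(propan-2-yl)oxiran-2-yl]methanol
Conditions: Ti(OiPr)4 (10 mol%), D-(−)-diethyl tartrate (12 mol%), t-BuOOH (2 equiv), 4 Å MS, CH2Cl2, −20 °C
Reagents that add atoms: tert-butyl hydroperoxide, CC(C)(C)OO
Why: Sharpless asymmetric epoxidation of a 3,3-disubstituted allylic alcohol; the D-(−)-tartrate should give the (2R,3R)-epoxy alcohol (mirror image of the (2S,3S) series from L-(+)-tartrate), setting C4 and C5, while the diene, which has no directing hydroxyl, stays intact.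

**Step 10**
Reactants: 15 [(2R,3R)-3-{(2S,3Z,5E)-2-[(tert-butyldimethylsilyl)oxy]-3-methylhepta-3,5-dien-1-yl}-3-(propan-2-yl)oxiran-2-yl]methanol
Product: 16 (2S,3R)-3-{(2S,3Z,5E)-2-[(tert-butyldimethylsilyl)oxy]-3-methylhepta-3,5-dien-1-yl}-3-(propan-2-yl)oxirane-2-carbaldehyde
Conditions: Dess–Martin periodinane (1.3 equiv), pyridine, CH2Cl2, 0 °C to rt
Reagents that add atoms: none
Why: Buffered Dess–Martin oxidation converts epoxy alcohols into epoxy aldehydes without opening the oxirane (the descriptor at C2 of the oxirane changes only through priorities).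

**Step 11**
Reactants: 16 (2S,3R)-3-{(2S,3Z,5E)-2-[(tert-butyldimethylsilyl)oxy]-3-methylhepta-3,5-dien-1-yl}-3-(propan-2-yl)oxirane-2-carbaldehyde
Product: 17 1-[(2R,3R)-3-{(2S,3Z,5E)-2-[(tert-butyldimethylsilyl)oxy]-3-methylhepta-3,5-dien-1-yl}-3-(propan-2-yl)oxiran-2-yl]ethan-1-ol (both carbinol epimers)
Conditions: MeMgBr (1.2 equiv), THF, −78 °C
Reagents that add atoms: methylmagnesium bromide, C[Mg]Br
Why: Grignard addition to the aldehyde at low temperature; the new carbinol centre need not be controlled because it is oxidised in step 12.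

**Step 12**
Reactants: 17 1-[(2R,3R)-3-{(2S,3Z,5E)-2-[(tert-butyldimethylsilyl)oxy]-3-methylhepta-3,5-dien-1-yl}-3-(propan-2-yl)oxiran-2-yl]ethan-1-ol
Product: 18 1-[(2S,3R)-3-{(2S,3Z,5E)-2-[(tert-butyldimethylsilyl)oxy]-3-methylhepta-3,5-dien-1-yl}-3-(propan-2-yl)oxiran-2-yl]ethan-1-one
Conditions: Dess–Martin periodinane (1.3 equiv), pyridine, CH2Cl2, rt
Reagents that add atoms: none
Why: Dess–Martin oxidation of the secondary alcohol gives the epoxy methyl ketone and removes the uncontrolled centre.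

**Step 13**
Reactants: 18 1-[(2S,3R)-3-{(2S,3Z,5E)-2-[(tert-butyldimethylsilyl)oxy]-3-methylhepta-3,5-dien-1-yl}-3-(propan-2-yl)oxiran-2-yl]ethan-1-one
Product: 20 triethyl{[1-[(2S,3R)-3-{(2S,3Z,5E)-2-[(tert-butyldimethylsilyl)oxy]-3-methylhepta-3,5-dien-1-yl}-3-(propan-2-yl)oxiran-2-yl]ethenyl]oxy}silane, via lithium enolate 19 (not isolated)
Conditions: LiN(SiMe3)2 (1.2 equiv), Et3SiCl (1.5 equiv), THF, −78 °C
Reagents that add atoms: chlorotriethylsilane, CC[Si](CC)(CC)Cl
Why: Kinetic deprotonation can only occur at the methyl group (the oxirane C–H is not enolisable) and O-silylation of the enolate gives the epoxy enol silane.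

**Step 14**
Reactants: 20 triethyl{[1-[(2S,3R)-3-{(2S,3Z,5E)-2-[(tert-butyldimethylsilyl)oxy]-3-methylhepta-3,5-dien-1-yl}-3-(propan-2-yl)oxiran-2-yl]ethenyl]oxy}silane
Product: 23 2β-[(tert-butyldimethylsilyl)oxy]-4α-hydroxy-5βH-dauc-9-en-6-one (cis-fused; C14 and C15 methyls β), via silyl epoxonium triflate 21 (not isolated), via triethylsilyl ether 22 (not isolated)
Conditions: Et3SiOTf (20 mol%), CH2Cl2 (0.01 M), −78 °C; then 1 M aq. HCl, THF, 0 °C
Reagents that add atoms: none
Why: Et3SiOTf silylates the oxirane oxygen (21); the C5–O bond, which is allylic to the enol silane and therefore carries the developing 2-silyloxyallyl cation, is then attacked from the backside by diene terminus C1 while enol-silane carbon C7 bonds to C8 on the same face of the s-cis diene, and loss of the silyl group from the resulting silyloxycarbenium ion returns Et3SiOTf and leaves the C6 ketone with the C4 oxygen as its silyl ether (22). The closest known reaction type is the silyl-triflate-catalysed (4+3) cycloaddition of epoxy enol silanes with dienes, known in inter- and intramolecular form and stereospecific with inversion at the oxirane carbon. The five-membered ring closes through C1–C5 alone, as an endo opening of the oxirane by the tethered alkene (both oxirane carbons end up in the new ring, made feasible by the cation-stabilising enol silane), and the seven-membered ring closes through C1–C5 plus C7–C8 as a type-1 intramolecular (4+3) cycloaddition, suprafacial on both partners. C5 is set by inversion at the (2S)-oxirane carbon and C4 is carried unchanged from step 9; C1 is set relative to C5 by the (Z)-C1=C10 geometry, which puts the three-atom tether on the inside of the diene so that only the cis-fused transition state can be reached; C8 follows from the (E)-propenyl terminus (C14 outside like C15, hence both methyls β and H-8 α). The existing C2 centre is matched: in the reactive conformer C2–H lies in the diene plane (minimal allylic 1,3-strain) and the silyloxy group points to the convex face. The step needs (4+3) closure to win over (3+2) closure at C10 and over 1,2-shift (Meinwald-type) of the activated oxirane; high dilution, −78 °C, the catalytic silyl triflate and the tether, which lets the diene reach only C5, are meant to secure this.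

**Step 15**
Reactants: 23 2β-[(tert-butyldimethylsilyl)oxy]-4α-hydroxy-5βH-dauc-9-en-6-one
Product: 24 2β-[(tert-butyldimethylsilyl)oxy]-5βH-dauc-9-ene-4α,6β-diol
Conditions: Me4NBH(OAc)3 (5 equiv), MeCN/AcOH (1:1), −20 °C to rt
Reagents that add atoms: none
Why: Evans–Saksena hydroxyl-directed reduction: the tertiary 4α-hydroxyl, which is cis to C6 on the cyclopentane, should bind boron and deliver hydride to the α-face of the C6 ketone, giving the 6β-alcohol (1,3-anti diol).

**Step 16**
Reactants: 24 2β-[(tert-butyldimethylsilyl)oxy]-5βH-dauc-9-ene-4α,6β-diol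
Product: 26 2β-[(tert-butyldimethylsilyl)oxy]-8α,9α-epoxy-5βH-daucane-4α,6β,10α-triol, via allylic hydroperoxide 25 (not isolated)
Conditions: O2, tetraphenylporphyrin (1 mol%), visible light, CH2Cl2, 0 °C; then Ti(OiPr)4 (0.3 equiv), −20 to 0 °C
Reagents that add atoms: oxygen, O=O
Why: Schenck ene reaction of singlet oxygen, suprafacial and regiospecific here because C1 is quaternary (oxygen bonds to C10 on the α-face from which the only allylic hydrogen, H-8α, is taken), followed by titanium-mediated oxygen transfer from the hydroperoxide to the new C8=C9 bond syn to the C10–O bond, as in hydroxyl-directed epoxidation of cycloheptenols, which sets C8, C9 and C10.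

**Step 17**
Reactants: 26 2β-[(tert-butyldimethylsilyl)oxy]-8α,9α-epoxy-5βH-daucane-4α,6β,10α-triol; 27 tigloyl chloride [(2E)-2-methylbut-2-enoyl chloride]
Product: 28 2β-[(tert-butyldimethylsilyl)oxy]-8α,9α-epoxy-4α-hydroxy-5βH-daucane-6β,10α-diyl bis[(2E)-2-methylbut-2-enoate]
Conditions: 27 (4 equiv), Et3N (6 equiv), DMAP (1 equiv), CH2Cl2, 0 to 40 °C
Reagents that add atoms: none
Why: DMAP-catalysed acylation of the two secondary alcohols; the tertiary, isopropyl-flanked C4 hydroxyl should not react, the base protects the oxirane from HCl, and the (E)-acyl group is the stable isomer.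

**Step 18**
Reactants: 28 2β-[(tert-butyldimethylsilyl)oxy]-8α,9α-epoxy-4α-hydroxy-5βH-daucane-6β,10α-diyl bis[(2E)-2-methylbut-2-enoate]
Product: 29 (1S,2S,4R,5S,6S,8S,9R,10R)-8,9-epoxy-2,4-dihydroxydaucane-6,10-diyl bis[(2E)-2-methylbut-2-enoate] (CNP0265715.1)
Conditions: HF·pyridine, pyridine, THF, 0 °C to rt
Reagents that add atoms: none
Why: Buffered fluoride desilylation cleaves the silyl ether without base, so ester migration to the liberated C2 hydroxyl and oxirane opening should be avoided.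

**Compound list**
1 | prop-2-yn-1-ol (propargyl alcohol) | OCC#C | starting material
2 | bromomagnesium (2Z)-3-(bromomagnesio)-2-methylprop-2-en-1-olate | Br[Mg]OC/C(C)=C\[Mg]Br | intermediate
3 | (2Z)-3-iodo-2-methylprop-2-en-1-ol | OC/C(C)=C\I | intermediate
4 | (2Z)-3-iodo-2-methylprop-2-enal | O=C/C(C)=C\I | intermediate
5 | allenylboronic acid pinacol ester | C=C=CB1OC(C)(C)C(C)(C)O1 | starting material
6 | (1Z,3S)-1-iodo-2-methylhex-1-en-5-yn-3-ol | C#CC[C@H](O)/C(C)=C\I | intermediate
7 | tert-butyl{[(1Z,3S)-1-iodo-2-methylhex-1-en-5-yn-3-yl]oxy}dimethylsilane | C#CC[C@H](O[Si](C)(C)C(C)(C)C)/C(C)=C\I | intermediate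
8 | (E)-prop-1-en-1-ylboronic acid | C/C=C/B(O)O | starting material
9 | tert-butyldimethyl{[(4S,5Z,7E)-5-methylnona-5,7-dien-1-yn-4-yl]oxy}silane | C#CC[C@H](O[Si](C)(C)C(C)(C)C)/C(C)=C\C=C\C | intermediate
10 | lithium acetylide of 9 | [Li]C#CC[C@H](O[Si](C)(C)C(C)(C)C)/C(C)=C\C=C\C | intermediate
11 | methyl (5S,6Z,8E)-5-[(tert-butyldimethylsilyl)oxy]-6-methyldeca-6,8-dien-2-ynoate | COC(=O)C#CC[C@H](O[Si](C)(C)C(C)(C)C)/C(C)=C\C=C\C | intermediate
12 | alkenylcopper adduct (copper at C2, cis to isopropyl) | COC(=O)/C([Cu])=C(/C(C)C)C[C@H](O[Si](C)(C)C(C)(C)C)/C(C)=C\C=C\C | intermediate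
13 | methyl (2E,5S,6Z,8E)-5-[(tert-butyldimethylsilyl)oxy]-6-methyl-3-(propan-2-yl)deca-2,6,8-trienoate | COC(=O)/C=C(/C(C)C)C[C@H](O[Si](C)(C)C(C)(C)C)/C(C)=C\C=C\C | intermediate
14 | (2E,5S,6Z,8E)-5-[(tert-butyldimethylsilyl)oxy]-6-methyl-3-(propan-2-yl)deca-2,6,8-trien-1-ol | OC/C=C(/C(C)C)C[C@H](O[Si](C)(C)C(C)(C)C)/C(C)=C\C=C\C | intermediate
15 | [(2R,3R)-3-{(2S,3Z,5E)-2-[(tert-butyldimethylsilyl)oxy]-3-methylhepta-3,5-dien-1-yl}-3-(propan-2-yl)oxiran-2-yl]methanol | OC[C@H]1O[C@@]1(C(C)C)C[C@H](O[Si](C)(C)C(C)(C)C)/C(C)=C\C=C\C | intermediate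
16 | (2S,3R)-3-{(2S,3Z,5E)-2-[(tert-butyldimethylsilyl)oxy]-3-methylhepta-3,5-dien-1-yl}-3-(propan-2-yl)oxirane-2-carbaldehyde | O=C[C@H]1O[C@@]1(C(C)C)C[C@H](O[Si](C)(C)C(C)(C)C)/C(C)=C\C=C\C | intermediate
17 | 1-[(2R,3R)-3-{(2S,3Z,5E)-2-[(tert-butyldimethylsilyl)oxy]-3-methylhepta-3,5-dien-1-yl}-3-(propan-2-yl)oxiran-2-yl]ethan-1-ol (both carbinol epimers) | CC(O)[C@H]1O[C@@]1(C(C)C)C[C@H](O[Si](C)(C)C(C)(C)C)/C(C)=C\C=C\C | intermediate
18 | 1-[(2S,3R)-3-{(2S,3Z,5E)-2-[(tert-butyldimethylsilyl)oxy]-3-methylhepta-3,5-dien-1-yl}-3-(propan-2-yl)oxiran-2-yl]ethan-1-one | CC(=O)[C@H]1O[C@@]1(C(C)C)C[C@H](O[Si](C)(C)C(C)(C)C)/C(C)=C\C=C\C | intermediate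
19 | lithium enolate of 18 | [Li]OC(=C)[C@H]1O[C@@]1(C(C)C)C[C@H](O[Si](C)(C)C(C)(C)C)/C(C)=C\C=C\C | intermediate
20 | triethyl{[1-[(2S,3R)-3-{(2S,3Z,5E)-2-[(tert-butyldimethylsilyl)oxy]-3-methylhepta-3,5-dien-1-yl}-3-(propan-2-yl)oxiran-2-yl]ethenyl]oxy}silane | C=C(O[Si](CC)(CC)CC)[C@H]1O[C@@]1(C(C)C)C[C@H](O[Si](C)(C)C(C)(C)C)/C(C)=C\C=C\C | intermediate
21 | O-triethylsilyl epoxonium triflate of 20 | C=C(O[Si](CC)(CC)CC)[C@H]1[O+]([Si](CC)(CC)CC)[C@@]1(C(C)C)C[C@H](O[Si](C)(C)C(C)(C)C)/C(C)=C\C=C\C.[O-]S(=O)(=O)C(F)(F)F | intermediate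
22 | 2β-[(tert-butyldimethylsilyl)oxy]-4α-[(triethylsilyl)oxy]-5βH-dauc-9-en-6-one | O=C1C[C@@H](C)C=C[C@@]2(C)[C@@H]1[C@](O[Si](CC)(CC)CC)(C(C)C)C[C@@H]2O[Si](C)(C)C(C)(C)C | intermediate
23 | 2β-[(tert-butyldimethylsilyl)oxy]-4α-hydroxy-5βH-dauc-9-en-6-one | O=C1C[C@@H](C)C=C[C@@]2(C)[C@@H]1[C@](O)(C(C)C)C[C@@H]2O[Si](C)(C)C(C)(C)C | intermediate
24 | 2β-[(tert-butyldimethylsilyl)oxy]-5βH-dauc-9-ene-4α,6β-diol | O[C@H]1C[C@@H](C)C=C[C@@]2(C)[C@@H]1[C@](O)(C(C)C)C[C@@H]2O[Si](C)(C)C(C)(C)C | intermediate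
25 | 2β-[(tert-butyldimethylsilyl)oxy]-10α-hydroperoxy-5βH-dauc-8-ene-4α,6β-diol | O[C@H]1CC(C)=C[C@H](OO)[C@@]2(C)[C@@H]1[C@](O)(C(C)C)C[C@@H]2O[Si](C)(C)C(C)(C)C | intermediate
26 | 2β-[(tert-butyldimethylsilyl)oxy]-8α,9α-epoxy-5βH-daucane-4α,6β,10α-triol | O[C@H]1C[C@]2(C)O[C@@H]2[C@H](O)[C@@]2(C)[C@@H]1[C@](O)(C(C)C)C[C@@H]2O[Si](C)(C)C(C)(C)C | intermediate
27 | tigloyl chloride [(2E)-2-methylbut-2-enoyl chloride] | C/C=C(\C)C(Cl)=O | starting material
28 | 2β-[(tert-butyldimethylsilyl)oxy]-8α,9α-epoxy-4α-hydroxy-5βH-daucane-6β,10α-diyl bis[(2E)-2-methylbut-2-enoate] | C/C=C(\C)C(=O)O[C@H]1C[C@]2(C)O[C@@H]2[C@H](OC(=O)/C(C)=C/C)[C@@]2(C)[C@@H]1[C@](O)(C(C)C)C[C@@H]2O[Si](C)(C)C(C)(C)C | intermediate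
29 | (1S,2S,4R,5S,6S,8S,9R,10R)-8,9-epoxy-2,4-dihydroxydaucane-6,10-diyl bis[(2E)-2-methylbut-2-enoate] (CNP0265715.1) | C/C=C(\C)C(=O)O[C@H]1C[C@]2(C)O[C@@H]2[C@H](OC(=O)/C(C)=C/C)[C@@]2(C)[C@@H]1[C@](O)(C(C)C)C[C@@H]2O | target

**Totals**
Total step count: 18. Longest linear sequence: 18 steps (from propargyl alcohol).

**Steps most likely to fail**

Step 14. The (Z)-diene may react through its s-trans conformer and close to a five-membered ketone at C10 ((3+2) pathway), the silylated oxirane may undergo a 1,2-alkyl shift before the diene captures it, or the allylic C2 silyl ether may ionise. The fallback generates a free oxyallyl cation by dehydrohalogenation instead of by Lewis-acid opening of the oxirane. It sets out from ketone 18: MgBr2·OEt2 (Et2O, −20 °C) should open the chelated epoxy ketone at C5 with inversion to give (3R,4R,6S,7Z,9E)-3-bromo-6-[(tert-butyldimethylsilyl)oxy]-4-hydroxy-7-methyl-4-(propan-2-yl)undeca-7,9-dien-2-one F1. Silylation with Et3SiOTf and 2,6-lutidine (CH2Cl2, −78 °C) should give its 4-O-triethylsilyl ether F2, which cannot close back to the oxirane. Triethylamine in 2,2,2-trifluoroethanol (rt) should then enolise the methyl ketone and expel bromide. The resulting oxyallyl cation is longer-lived and reversibly solvated, so it can wait for the s-cis diene and undergo the intramolecular (4+3) cycloaddition. The fallback rejoins the route at silyl ether 22, which is hydrolysed to 23 as in step 14.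

Step 16. The ene reaction of the cis-disubstituted alkene next to the quaternary centre may be too slow, so that over-oxidation or incomplete oxygen transfer takes over.

Step 15. If the hindered tertiary alkoxide does not bind boron, hydride is delivered from the open β-face and the 6α-alcohol forms. The fallback accepts this facial preference and corrects it by inversion. It sets out from ketone 23: NaBH4 with CeCl3·7H2O (MeOH, −78 °C) should give 2β-[(tert-butyldimethylsilyl)oxy]-5βH-dauc-9-ene-4α,6α-diol F3. Mitsunobu inversion (PPh3, diisopropyl azodicarboxylate, 4-nitrobenzoic acid, toluene, 0 °C to rt) should give 2β-[(tert-butyldimethylsilyl)oxy]-4α-hydroxy-5βH-dauc-9-en-6β-yl 4-nitrobenzoate F4. Methanolysis (K2CO3, MeOH, rt) then rejoins the route at diol 24.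

**Further compounds**
F1 | step 14 | (3R,4R,6S,7Z,9E)-3-bromo-6-[(tert-butyldimethylsilyl)oxy]-4-hydroxy-7-methyl-4-(propan-2-yl)undeca-7,9-dien-2-one | CC(=O)[C@H](Br)[C@](O)(C(C)C)C[C@H](O[Si](C)(C)C(C)(C)C)/C(C)=C\C=C\C
F2 | step 14 | (3R,4R,6S,7Z,9E)-3-bromo-6-[(tert-butyldimethylsilyl)oxy]-7-methyl-4-(propan-2-yl)-4-[(triethylsilyl)oxy]undeca-7,9-dien-2-one | CC(=O)[C@H](Br)[C@](O[Si](CC)(CC)CC)(C(C)C)C[C@H](O[Si](C)(C)C(C)(C)C)/C(C)=C\C=C\C
F3 | step 15 | 2β-[(tert-butyldimethylsilyl)oxy]-5βH-dauc-9-ene-4α,6α-diol | O[C@@H]1C[C@@H](C)C=C[C@@]2(C)[C@@H]1[C@](O)(C(C)C)C[C@@H]2O[Si](C)(C)C(C)(C)C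
F4 | step 15 | 2β-[(tert-butyldimethylsilyl)oxy]-4α-hydroxy-5βH-dauc-9-en-6β-yl 4-nitrobenzoate | O=C(O[C@H]1C[C@@H](C)C=C[C@@]2(C)[C@@H]1[C@](O)(C(C)C)C[C@@H]2O[Si](C)(C)C(C)(C)C)c1ccc(cc1)[N+](=O)[O-]
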